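**Plan**
- Retrosynthesis: unmask the four phenols; cut the C2–C1' bond between the γ-pyrone ring (ring C) and the resorcinol ring (ring B), giving an 8-prenylchromone C2–H and a resorcinol diether C–H; return the prenyl group from C8 to O5 (para-Claisen–Cope); strip the O-substituents back to 5,7-dihydroxychromone.
- Enabling feature: C2 is the β-carbon of the vinylogous ester O1–C2=C3–C4=O of ring C, so silylation of the C4 carbonyl oxygen turns ring C into a benzopyrylium ion electrophilic at C2. C1' of ring B lies ortho to O2' and para to O4', the innate nucleophilic carbon of a resorcinol diether. Both partners can therefore be joined as C–H compounds, and a hydride abstraction from C2 restores the pyrone.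
- Forward order: rings A/C and ring B are bought intact and no ring is built. Prenyl goes onto O5 and then to C8, acetates are placed on O5/O7 to keep the cation electrophilic, the two halves are joined, and one methanolysis frees all phenols.
- Stereochemistry: the target has none; the transient C2 stereocentre of the adduct forms racemic and is erased by the oxidation.

Key step: step 6

Remark: the target has no stereocentre and no stereogenic double bond (the prenyl alkene carries two methyl groups), so it is one achiral compound and no enantiocontrol is needed.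

**Route**

Step 1
Reactants: 1 5,7-dihydroxy-4H-chromen-4-one
Product: 2 5-hydroxy-4-oxo-4H-chromen-7-yl acetate
Conditions: Ac2O (1.05 equiv), pyridine, 0 °C to rt
Reagents that add atoms: acetic anhydride, CC(=O)OC(C)=O
Why: Selective O-acylation, because the 5-OH is hydrogen-bonded to the C4 carbonyl and far less nucleophilic than the free, more acidic 7-OH.

Step 2
Reactants: 2 5-hydroxy-4-oxo-4H-chromen-7-yl acetate; 3 3-methylbut-2-en-1-ol
Product: 4 5-[(3-methylbut-2-en-1-yl)oxy]-4-oxo-4H-chromen-7-yl acetate
Conditions: PPh3, DIAD, THF, 0 °C to rt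
Reagents that add atoms: none
Why: Mitsunobu etherification, in which the phosphonium-activated primary allylic alcohol is displaced by the only free phenol under neutral conditions that leave the 7-acetate in place, as precedented for 7-O-acyl-5-hydroxyflavonoids.

Step 3
Reactants: 4 5-[(3-methylbut-2-en-1-yl)oxy]-4-oxo-4H-chromen-7-yl acetate
Product: 7 5-hydroxy-8-(3-methylbut-2-en-1-yl)-4-oxo-4H-chromen-7-yl acetate, via ortho-dienone 5 (not isolated), via para-dienone 6 (not isolated)
Conditions: Eu(fod)3 (10 mol %), CHCl3, 60 °C, sealed tube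
Reagents that add atoms: none
Why: Lewis-acid-accelerated para-Claisen–Cope rearrangement, in which Eu(III) bound at the C4 carbonyl/O5 site promotes the [3,3] shift to C6 (dienone 5), a second [3,3] shift carries the allyl unit to the free C8 position with restoration of the normal prenyl connectivity (dienone 6), and enolisation gives the phenol, as precedented for 5-O-prenyl flavonoids.

Step 4
Reactants: 7 5-hydroxy-8-(3-methylbut-2-en-1-yl)-4-oxo-4H-chromen-7-yl acetate
Product: 8 8-(3-methylbut-2-en-1-yl)-4-oxo-4H-chromene-5,7-diyl diacetate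
Conditions: Ac2O (1.5 equiv), Et3N, DMAP (cat.), CH2Cl2, rt
Reagents that add atoms: acetic anhydride, CC(=O)OC(C)=O
Why: DMAP-catalysed acylation overcomes the hydrogen bond of the 5-OH and gives a chromone whose ring A carries only electron-withdrawing O-acyl groups, as the key step requires.

Step 5
Reactants: 9 resorcinol (benzene-1,3-diol)
Product: 10 1,3-bis[(tert-butyldimethylsilyl)oxy]benzene
Conditions: TBSCl (2.2 equiv), imidazole (4 equiv), DMF, rt
Reagents that add atoms: tert-butyldimethylsilyl chloride, CC(C)(C)[Si](C)(C)Cl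
Why: Standard imidazole-mediated silylation of both phenols gives an arene that keeps the π-nucleophilicity of a resorcinol diether and can be unmasked by mild base.

Step 6
Reactants: 8 8-(3-methylbut-2-en-1-yl)-4-oxo-4H-chromene-5,7-diyl diacetate; 10 1,3-bis[(tert-butyldimethylsilyl)oxy]benzene
Product: 13 2-{2,4-bis[(tert-butyldimethylsilyl)oxy]phenyl}-8-(3-methylbut-2-en-1-yl)-4-oxo-4H-chromene-5,7-diyl diacetate, via siloxybenzopyrylium triflate 11 (not isolated), via 2H-chromene adduct 12 (not isolated)
Conditions: 8, TBSOTf (1.2 equiv), CH2Cl2, rt; slow addition to 10 (3 equiv) and 2,6-di-tert-butyl-4-methylpyridine (1.5 equiv), CH2Cl2, 0 °C to rt; then DDQ (1.2 equiv), 0 °C; aq. NaHCO3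
Reagents that add atoms: tert-butyldimethylsilyl trifluoromethanesulfonate, CC(C)(C)[Si](C)(C)OS(=O)(=O)C(F)(F)F (its atoms are held only by 11 and 12; none remain in 13)
Why: Proposed new method: O-silylation of the pyrone carbonyl of 8 gives the 4-siloxybenzopyrylium triflate 11, C2 of which is attacked by C4 of arene 10 in a Friedel–Crafts step, and the hindered pyridine removes the arenium proton to give silyl enol ether 12; DDQ then abstracts the C2 hydride of 12 (flanked by the ring oxygen, the enol ether and the electron-rich aryl group) to give a 4-siloxyflavylium ion, which passes its silyl group to the hydroquinone anion and leaves flavone 13. The closest known reaction types are the C2 addition of silyl enol ethers and other π-nucleophiles to 4-siloxybenzopyrylium salts and the DDQ dehydrogenation of silyl enol ethers and of flav-3-enes; the use of an aryl ether C–H nucleophile and the oxidation in the same flask are the untested parts. No ring is closed, and the only new stereocentre (C2 of 12, racemic) is destroyed by the oxidation, so no control element is needed. Attack at C2 rather than C4 of the cation should follow from the O-silyl group on C4 and the larger LUMO coefficient at C2, attack through C4 rather than C2 of the arene from the two flanking silyloxy groups, and sufficient electrophilicity from the two acetoxy groups on ring A. Double arylation of 10 and attack of enol ether 12 on unreacted 11 should be suppressed by the excess of 10 and the slow addition of 11, and the prenyl alkene should be spared because the base keeps the medium free of triflic acid and the C2–H bond of 12 is far more hydridic than the benzylic CH2 of the prenyl group on the acetoxy-deactivated ring.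

Step 7
Reactants: 13 2-{2,4-bis[(tert-butyldimethylsilyl)oxy]phenyl}-8-(3-methylbut-2-en-1-yl)-4-oxo-4H-chromene-5,7-diyl diacetate
Product: 14 2-(2,4-dihydroxyphenyl)-5,7-dihydroxy-8-(3-methylbut-2-en-1-yl)-4H-chromen-4-one
Conditions: K2CO3 (4 equiv), degassed MeOH, 0 °C to rt, Ar; then 1 M HCl to pH 5
Reagents that add atoms: none
Why: Carbonate-promoted methanolysis should cleave both aryl acetates (transesterification) and both aryl silyl ethers (methoxide attack at silicon, phenoxide leaving group), while the C-prenyl group and the γ-pyrone are inert to mild base.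

**Compound list**

1 | 5,7-dihydroxy-4H-chromen-4-one | O=c1ccoc2cc(O)cc(O)c12 | starting material
2 | 5-hydroxy-4-oxo-4H-chromen-7-yl acetate | CC(=O)Oc1cc(O)c2c(=O)ccoc2c1 | intermediate
3 | 3-methylbut-2-en-1-ol (prenyl alcohol) | CC(C)=CCO | starting material
4 | 5-[(3-methylbut-2-en-1-yl)oxy]-4-oxo-4H-chromen-7-yl acetate | CC(C)=CCOc1cc(OC(C)=O)cc2occc(=O)c12 | intermediate
5 | ortho-dienone: 6-(2-methylbut-3-en-2-yl)-4,5-dioxo-5,6-dihydro-4H-chromen-7-yl acetate (racemic, formed in the flask) | C=CC(C)(C)C1C(OC(C)=O)=CC2=C(C1=O)C(=O)C=CO2 | intermediate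
6 | para-dienone: 8-(3-methylbut-2-en-1-yl)-4,5-dioxo-5,8-dihydro-4H-chromen-7-yl acetate (racemic, formed in the flask) | CC(C)=CCC1C(OC(C)=O)=CC(=O)C2=C1OC=CC2=O | intermediate
7 | 5-hydroxy-8-(3-methylbut-2-en-1-yl)-4-oxo-4H-chromen-7-yl acetate | CC(C)=CCc1c(OC(C)=O)cc(O)c2c(=O)ccoc12 | intermediate
8 | 8-(3-methylbut-2-en-1-yl)-4-oxo-4H-chromene-5,7-diyl diacetate | CC(C)=CCc1c(OC(C)=O)cc(OC(C)=O)c2c(=O)ccoc12 | intermediate
9 | resorcinol (benzene-1,3-diol) | Oc1cccc(O)c1 | starting material
10 | 1,3-bis[(tert-butyldimethylsilyl)oxy]benzene | CC(C)(C)[Si](C)(C)Oc1cccc(O[Si](C)(C)C(C)(C)C)c1 | intermediate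
11 | siloxybenzopyrylium triflate: 5,7-diacetoxy-4-[(tert-butyldimethylsilyl)oxy]-8-(3-methylbut-2-en-1-yl)chromenylium trifluoromethanesulfonate (formed in the flask) | CC(C)=CCc1c(OC(C)=O)cc(OC(C)=O)c2c(O[Si](C)(C)C(C)(C)C)cc[o+]c12.[O-]S(=O)(=O)C(F)(F)F | intermediate
12 | 2H-chromene adduct: 2-{2,4-bis[(tert-butyldimethylsilyl)oxy]phenyl}-4-[(tert-butyldimethylsilyl)oxy]-8-(3-methylbut-2-en-1-yl)-2H-chromene-5,7-diyl diacetate (racemic at C2, formed in the flask) | CC(C)=CCc1c(OC(C)=O)cc(OC(C)=O)c2c1OC(c1ccc(O[Si](C)(C)C(C)(C)C)cc1O[Si](C)(C)C(C)(C)C)C=C2O[Si](C)(C)C(C)(C)C | intermediate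
13 | 2-{2,4-bis[(tert-butyldimethylsilyl)oxy]phenyl}-8-(3-methylbut-2-en-1-yl)-4-oxo-4H-chromene-5,7-diyl diacetate | CC(C)=CCc1c(OC(C)=O)cc(OC(C)=O)c2c(=O)cc(-c3ccc(O[Si](C)(C)C(C)(C)C)cc3O[Si](C)(C)C(C)(C)C)oc12 | intermediate
14 | 2-(2,4-dihydroxyphenyl)-5,7-dihydroxy-8-(3-methylbut-2-en-1-yl)-4H-chromen-4-one | CC(C)=CCc1c(O)cc(O)c2c(=O)cc(-c3ccc(O)cc3O)oc12 | target

**Count and risks**

Total step count: 7. Longest linear sequence: 6 steps (1 to 14 through steps 1, 2, 3, 4, 6 and 7); step 5 is the one-step side branch.

Steps most likely to fail: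

1. Step 6. The arene may add too slowly to the acetoxy-substituted pyrylium ion. Enol ether 12 may add to unreacted 11 and give oligomers. DDQ may also attack the prenyl side chain. The fallback forms the same bond with a boron nucleophile and known reactions. From 10, bromination with NBS in MeCN should give 4-bromo-1,3-bis[(tert-butyldimethylsilyl)oxy]benzene F1. Miyaura borylation (B2pin2, Pd(dppf)Cl2, KOAc, dioxane) should give the pinacol boronate 2-{2,4-bis[(tert-butyldimethylsilyl)oxy]phenyl}-4,4,5,5-tetramethyl-1,3,2-dioxaborolane F2. Rhodium(I)-catalysed 1,4-addition of F2 to chromone 8 (Hayashi–Miyaura type, [Rh(OH)(cod)]2, aqueous dioxane, no added base so that the acetates survive) should give the racemic flavanone 2-{2,4-bis[(tert-butyldimethylsilyl)oxy]phenyl}-8-(3-methylbut-2-en-1-yl)-4-oxochromane-5,7-diyl diacetate F3. Dehydrogenation of F3 with DDQ in hot dioxane, a standard flavanone-to-flavone oxidation, returns to the route at 13.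

2. Step 3. The ortho-dienone may enolise before the Cope shift, which would leave the 1,1-dimethylallyl group on C6, or the allylic ether may be cleaved by the Lewis acid. The fallback avoids the 5-O-prenyl ether altogether. From 1, alkylation of the more acidic 7-OH with prenyl bromide and K2CO3 in acetone should give 5-hydroxy-7-[(3-methylbut-2-en-1-yl)oxy]-4H-chromen-4-one F4. A clay-promoted 1,3-shift of the prenyl group from oxygen to the ortho carbon (montmorillonite K10, CH2Cl2, rt) should give 5,7-dihydroxy-8-(3-methylbut-2-en-1-yl)-4H-chromen-4-one F5, to be separated from its 6-prenyl isomer. Exhaustive acetylation of F5 (Ac2O, pyridine, DMAP) returns to the route at 8.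

3. Step 2. Alkylation at the hydrogen-bonded 5-OH may be slow enough for the betaine to remove or transfer the 7-acetyl group. The fallback replaces the redox condensation by a phenoxide alkylation on a base-stable silyl ether. From 1, selective silylation of the 7-OH (TIPSCl, imidazole, DMF) should give 5-hydroxy-7-[(triisopropylsilyl)oxy]-4H-chromen-4-one F6. Williamson alkylation of the 5-OH (prenyl bromide, K2CO3, acetone, reflux) should give 5-[(3-methylbut-2-en-1-yl)oxy]-7-[(triisopropylsilyl)oxy]-4H-chromen-4-one F7. Treatment of F7 with TBAF in THF at 0 °C and trapping of the 7-phenoxide with Ac2O in the same flask returns to the route at 4.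

**Further compounds**

F1 | step 6 | 4-bromo-1,3-bis[(tert-butyldimethylsilyl)oxy]benzene | CC(C)(C)[Si](C)(C)Oc1ccc(Br)c(O[Si](C)(C)C(C)(C)C)c1
F2 | step 6 | 2-{2,4-bis[(tert-butyldimethylsilyl)oxy]phenyl}-4,4,5,5-tetramethyl-1,3,2-dioxaborolane | CC(C)(C)[Si](C)(C)Oc1ccc(B2OC(C)(C)C(C)(C)O2)c(O[Si](C)(C)C(C)(C)C)c1
F3 | step 6 | 2-{2,4-bis[(tert-butyldimethylsilyl)oxy]phenyl}-8-(3-methylbut-2-en-1-yl)-4-oxochromane-5,7-diyl diacetate (racemic) | CC(C)=CCc1c(OC(C)=O)cc(OC(C)=O)c2c1OC(c1ccc(O[Si](C)(C)C(C)(C)C)cc1O[Si](C)(C)C(C)(C)C)CC2=O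
F4 | step 3 | 5-hydroxy-7-[(3-methylbut-2-en-1-yl)oxy]-4H-chromen-4-one | CC(C)=CCOc1cc(O)c2c(=O)ccoc2c1
F5 | step 3 | 5,7-dihydroxy-8-(3-methylbut-2-en-1-yl)-4H-chromen-4-one | CC(C)=CCc1c(O)cc(O)c2c(=O)ccoc12
F6 | step 2 | 5-hydroxy-7-[(triisopropylsilyl)oxy]-4H-chromen-4-one | CC(C)[Si](Oc1cc(O)c2c(=O)ccoc2c1)(C(C)C)C(C)C
F7 | step 2 | 5-[(3-methylbut-2-en-1-yl)oxy]-7-[(triisopropylsilyl)oxy]-4H-chromen-4-one | CC(C)=CCOc1cc(O[Si](C(C)C)(C(C)C)C(C)C)cc2occc(=O)c12
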